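Retrosynthesis: the three O‑benzyl bonds are cut first, then the two C3''–CH3 bonds of the side‑chain carbinol, with C3'' reconnected to O5 as a lactone carbonyl. Next come the C2 one‑carbon unit of ring C, the C4–C4a acyl bond, and the lactone itself (C6–C1'' and O5–C3''), leading back to phloroglucinol and acrylic acid.
Enabling feature: the 3‑hydroxy‑3‑methylbutyl chain at C6 is ortho to the C5 oxygen of ring A, so C1''–C3'' and O5 can be carried as a six‑membered aryl lactone (O5–C(=O)–CH2–CH2–C6) fused to ring A.
Forward order: the lactone ring is fused onto phloroglucinol (ring A) first. Ring B arrives as an arylacetonitrile by Hoesch acylation at the carbon that becomes C4a. Ring C closes onto the only free ortho hydroxyl, which places the chain at C6. O7 is benzylated, two equivalents of MeMgBr open the lactone, and hydrogenolysis finishes the route.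
Stereochemistry: the target has no stereocentre and no stereogenic double bond, so nothing has to be set.

Key step: step 6

Remark: 2,4‑bis(benzyloxy)benzaldehyde is taken as a commercial starting material. Intermediates 6 and 10 are alkene‑isomer mixtures whose geometry is lost in the next event, so their SMILES carry no double‑bond descriptor. Isoflavone locants (5, 6, 7, 2', 4', 1''–3'') are used for the final ring system.

**Route**

Step 1
Reactants: 1 phloroglucinol; 2 acrylic acid
Product: 4 5,7-dihydroxychroman-2-one, via 3-(2,4,6-trihydroxyphenyl)propanoic acid 3 (not isolated)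
Conditions: Amberlyst-15 (sulfonated polystyrene resin, SO3H form), toluene, reflux, Dean–Stark; 2 equiv of 1
Reagents that add atoms: none
Why: acid‑catalysed Friedel–Crafts hydroarylation of acrylic acid by the threefold‑symmetric, very electron‑rich phloroglucinol, followed by lactonisation of acid 3 onto an ortho hydroxyl, is the usual phenol‑plus‑acrylic‑acid entry to 3,4‑dihydrocoumarins; symmetry removes any site issue, and the excess of 1 together with the less nucleophilic monoacylated ring of 4 should hold back a second annulation.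

Step 2
Reactants: 5 2,4-bis(benzyloxy)benzaldehyde
Product: 7 2-[2,4-bis(benzyloxy)phenyl]acetonitrile, via N-formyl sulfonyl enamide 6 (not isolated)
Conditions: TosMIC, KOt-Bu, DME, −40 °C; then MeOH, reflux
Reagents that add atoms: p-toluenesulfonylmethyl isocyanide (TosMIC), Cc1ccc(cc1)S(=O)(=O)C[N+]#[C-]
Why: the van Leusen reductive cyanation turns an aromatic aldehyde into the homologous arylacetonitrile in one flask (the TosMIC anion adds to the carbonyl, and enamide 6 is deformylated by methanol and loses sulfinate), and benzyl ethers are inert to KOt-Bu.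

Step 3
Reactants: 4 5,7-dihydroxychroman-2-one; 7 2-[2,4-bis(benzyloxy)phenyl]acetonitrile
Product: 9 8-{[2,4-bis(benzyloxy)phenyl]acetyl}-5,7-dihydroxychroman-2-one, via ketiminium chloride 8 (not isolated)
Conditions: ZnCl2, HCl (g), Et2O–dioxane, 0 °C; then H2O, 90 °C
Reagents that add atoms: water, O
Why: the Houben–Hoesch acylation of a free resorcinol‑type phenol by a nitrile is C‑selective and mild enough for the benzyl ethers and the lactone; attack is expected at C8 of 4, which is ortho to one hydroxyl and para to the other (the preferred site in orcinol‑type phenols and in 5,7‑dihydroxycoumarins), rather than at C6 between the two hydroxyls, and the free phenol ring of 4 should outrun the dialkoxyarene ring of 7 as the nucleophile.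

Step 4
Reactants: 9 8-{[2,4-bis(benzyloxy)phenyl]acetyl}-5,7-dihydroxychroman-2-one
Product: 11 9-[2,4-bis(benzyloxy)phenyl]-5-hydroxy-3,4-dihydro-2H,10H-pyrano[2,3-f]chromene-2,10-dione (the 7-hydroxy-2',4'-bis(benzyloxy)isoflavone carrying the C6–CH2CH2–C(=O)–O5 lactone), via enaminone 10 (not isolated)
Conditions: BF3·OEt2, DMF, 50 °C; then MsCl, 60 °C; aq. NaOAc work-up
Reagents that add atoms: N,N-dimethylformamide, CN(C)C=O
Why: this is the deoxybenzoin‑to‑isoflavone cyclocondensation under Vilsmeier‑type conditions, in which the DMF/MsCl iminium reagent aminomethylenates the activated methylene of the boron‑chelated ketone to give 10, whose only free ortho hydroxyl (the other ortho oxygen being held in the lactone) adds to the enamine carbon and expels dimethylamine, so ring C can close in one direction only while the acidic medium spares the aryl lactone from aminolysis.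

Step 5
Reactants: 11 7-hydroxy lactone-fused isoflavone
Product: 12 5-(benzyloxy)-9-[2,4-bis(benzyloxy)phenyl]-3,4-dihydro-2H,10H-pyrano[2,3-f]chromene-2,10-dione (the 7,2',4'-tris(benzyloxy)isoflavone carrying the C6–CH2CH2–C(=O)–O5 lactone)
Conditions: BnBr, K2CO3, acetone, reflux
Reagents that add atoms: benzyl bromide, BrCc1ccccc1
Why: Williamson etherification of the acidic 7‑hydroxyl (a vinylogous carboxylic acid) proceeds under anhydrous K2CO3, where the weakly nucleophilic phenoxide and carbonate should leave the aryl lactone closed.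

Step 6
Reactants: 12 tribenzyl lactone-fused isoflavone; 13 methylmagnesium bromide
Product: 15 7-(benzyloxy)-3-[2,4-bis(benzyloxy)phenyl]-5-hydroxy-6-(3-hydroxy-3-methylbutyl)-4H-chromen-4-one (7,2',4'-tri-O-benzyl luteone hydride), via methyl ketone magnesium phenoxide 14 (not isolated)
Conditions: MeMgBr (3 equiv), THF, −78 → 0 °C; then aq. NH4Cl
Reagents that add atoms: methylmagnesium bromide (the second equivalent, which delivers the second methyl group on C3''; the first equivalent is reactant 13), C[Mg]Br
Why: this is a Grignard double addition to an aryl ester: the first equivalent of 13 adds to the lactone carbonyl of 12, the tetrahedral alkoxide collapses and expels the ring A C5 phenoxide to give methyl ketone 14, and a second equivalent of the same reagent adds to that ketone, so both C3''–CH3 bonds form in one flask. The closest known reaction type is the conversion of 3,4‑dihydrocoumarins into 2‑(3‑hydroxy‑3‑methylbutyl)phenols with excess methylmagnesium halide. No ring is closed (the six‑membered lactone is opened) and no stereocentre arises, because the new carbinol carbon carries two identical methyl groups. The step needs chemoselectivity for the aryl lactone over the pyranone of ring C; an aryl ester is much more electrophilic at −78 °C than the vinylogous‑ester C4 carbonyl, and once the first addition has released the C5 phenoxide, its magnesium chelate with the C4 carbonyl deactivates the pyranone further. The benzyl ethers at O7, O2' and O4' are inert to the reagent, and the acid‑sensitive tertiary alcohol is formed under basic conditions and meets only NH4Cl on work‑up, so cyclisation onto O5 or O7 to a dimethylchroman should be avoided.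

Step 7
Reactants: 15 7,2',4'-tri-O-benzyl luteone hydride
Product: 16 luteone hydride, 3-(2,4-dihydroxyphenyl)-5,7-dihydroxy-6-(3-hydroxy-3-methylbutyl)-4H-chromen-4-one
Conditions: H2 (1 atm), 10% Pd/C, EtOAc–MeOH, rt
Reagents that add atoms: none
Why: catalytic hydrogenolysis of the three aryl benzyl ethers over Pd/C is neutral, so the tertiary alcohol should neither eliminate nor cyclise, and stopping after three equivalents of H2 should leave the C2=C3 bond of the pyranone intact.

**Compound list**

1 | phloroglucinol | Oc1cc(O)cc(O)c1 | starting material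
2 | acrylic acid | C=CC(=O)O | starting material
3 | 3-(2,4,6-trihydroxyphenyl)propanoic acid | OC(=O)CCc1c(O)cc(O)cc1O | intermediate
4 | 5,7-dihydroxychroman-2-one (5,7-dihydroxy-3,4-dihydrocoumarin) | O=C1CCc2c(O)cc(O)cc2O1 | intermediate
5 | 2,4-bis(benzyloxy)benzaldehyde | O=Cc1ccc(OCc2ccccc2)cc1OCc1ccccc1 | starting material
6 | N-{2-[2,4-bis(benzyloxy)phenyl]-1-(4-methylphenylsulfonyl)ethenyl}formamide (present as its potassium salt, alkene-isomer mixture) | O=CNC(=Cc1ccc(OCc2ccccc2)cc1OCc1ccccc1)S(=O)(=O)c1ccc(C)cc1 | intermediate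
7 | 2-[2,4-bis(benzyloxy)phenyl]acetonitrile | N#CCc1ccc(OCc2ccccc2)cc1OCc1ccccc1 | intermediate
8 | 2-[2,4-bis(benzyloxy)phenyl]-1-(5,7-dihydroxy-2-oxochroman-8-yl)ethan-1-iminium chloride | [NH2+]=C(Cc1ccc(OCc2ccccc2)cc1OCc1ccccc1)c1c(O)cc(O)c2c1OC(=O)CC2.[Cl-] | intermediate
9 | 8-{[2,4-bis(benzyloxy)phenyl]acetyl}-5,7-dihydroxychroman-2-one | O=C(Cc1ccc(OCc2ccccc2)cc1OCc1ccccc1)c1c(O)cc(O)c2c1OC(=O)CC2 | intermediate
10 | 8-{2-[2,4-bis(benzyloxy)phenyl]-3-(dimethylamino)prop-2-enoyl}-5,7-dihydroxychroman-2-one (held as its boron chelate, alkene-isomer mixture) | CN(C)C=C(C(=O)c1c(O)cc(O)c2c1OC(=O)CC2)c1ccc(OCc2ccccc2)cc1OCc1ccccc1 | intermediate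
11 | 9-[2,4-bis(benzyloxy)phenyl]-5-hydroxy-3,4-dihydro-2H,10H-pyrano[2,3-f]chromene-2,10-dione | O=C1CCc2c(O)cc3occ(-c4ccc(OCc5ccccc5)cc4OCc4ccccc4)c(=O)c3c2O1 | intermediate
12 | 5-(benzyloxy)-9-[2,4-bis(benzyloxy)phenyl]-3,4-dihydro-2H,10H-pyrano[2,3-f]chromene-2,10-dione | O=C1CCc2c(OCc3ccccc3)cc3occ(-c4ccc(OCc5ccccc5)cc4OCc4ccccc4)c(=O)c3c2O1 | intermediate
13 | methylmagnesium bromide | C[Mg]Br | starting material
14 | bromomagnesium 5-phenoxide of 7-(benzyloxy)-3-[2,4-bis(benzyloxy)phenyl]-5-hydroxy-6-(3-oxobutyl)-4H-chromen-4-one | CC(=O)CCc1c(OCc2ccccc2)cc2occ(-c3ccc(OCc4ccccc4)cc3OCc3ccccc3)c(=O)c2c1O[Mg]Br | intermediate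
15 | 7-(benzyloxy)-3-[2,4-bis(benzyloxy)phenyl]-5-hydroxy-6-(3-hydroxy-3-methylbutyl)-4H-chromen-4-one | CC(C)(O)CCc1c(OCc2ccccc2)cc2occ(-c3ccc(OCc4ccccc4)cc3OCc3ccccc3)c(=O)c2c1O | intermediate
16 | luteone hydride, 3-(2,4-dihydroxyphenyl)-5,7-dihydroxy-6-(3-hydroxy-3-methylbutyl)-4H-chromen-4-one | CC(C)(O)CCc1c(O)cc2occ(-c3ccc(O)cc3O)c(=O)c2c1O | target

**Step count**

Total: 7 steps. Longest linear sequence: 6 steps (1, 3, 4, 5, 6, 7, or equally 2, 3, 4, 5, 6, 7).

**Steps most likely to fail**

Step 3. The acyl group may enter at C6 of 4, between the two hydroxyls, as well as at C8, and the electron‑rich ring of 7 may compete as the arene partner. The fallback sets out from 1 and 7 and returns to the route at 12. A Houben–Hoesch reaction of symmetric phloroglucinol 1 with 7 should give 2-[2,4-bis(benzyloxy)phenyl]-1-(2,4,6-trihydroxyphenyl)ethanone F1 with no site issue. BF3·OEt2/DMF/MsCl should close it to 3-[2,4-bis(benzyloxy)phenyl]-5,7-dihydroxy-4H-chromen-4-one F2. BnBr/K2CO3 in acetone should alkylate only the non‑chelated 7‑hydroxyl, giving 7-(benzyloxy)-3-[2,4-bis(benzyloxy)phenyl]-5-hydroxy-4H-chromen-4-one F3. Benzyltrimethylammonium dichloroiodate (BnMe3N+ ICl2−) with CaCO3 in CH2Cl2–MeOH should iodinate ortho to the chelated 5‑hydroxyl, giving 7-(benzyloxy)-3-[2,4-bis(benzyloxy)phenyl]-5-hydroxy-6-iodo-4H-chromen-4-one F4. A Negishi coupling with BrZnCH2CH2CO2Et (Pd(OAc)2, SPhos, THF, reagent in excess because of the free 5‑hydroxyl) should give ethyl 3-{7-(benzyloxy)-3-[2,4-bis(benzyloxy)phenyl]-5-hydroxy-4-oxo-4H-chromen-6-yl}propanoate F5. TsOH in refluxing toluene should then lactonise the ester onto O5 and deliver 12, with the chain fixed at C6 by the iodination.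

Step 6. The Grignard reagent may attack the pyranone (C4 carbonyl or C2) before the lactone is consumed, or enolise ketone 14 so that the reaction stalls at the ketone stage. The fallback sets out from 11 and returns at 16. The 7‑hydroxy lactone 11 is used without benzylation. The first equivalent of MeMgBr converts the 7‑hydroxyl into its magnesium phenoxide, a vinylogous carboxylate that switches off the pyranone. Further MeMgBr (5 equiv in all, THF, 0 °C, with anhydrous CeCl3 if enolisation is seen) should open the lactone to 3-[2,4-bis(benzyloxy)phenyl]-5,7-dihydroxy-6-(3-hydroxy-3-methylbutyl)-4H-chromen-4-one F6. H2 over 10% Pd/C should then debenzylate F6 to 16.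

Step 7. Hydrogen may add to the C2=C3 bond of ring C before the hindered 2'‑benzyl ether is cleaved. The fallback sets out from 11 and returns at 16; it removes the benzyl ethers before the tertiary alcohol exists, when a Lewis acid can be tolerated. BCl3 with pentamethylbenzene in CH2Cl2 at −78 °C should give 9-(2,4-dihydroxyphenyl)-5-hydroxy-3,4-dihydro-2H,10H-pyrano[2,3-f]chromene-2,10-dione F7. TBSCl/imidazole in DMF should give 5-(tert-butyldimethylsilyloxy)-9-[2,4-bis(tert-butyldimethylsilyloxy)phenyl]-3,4-dihydro-2H,10H-pyrano[2,3-f]chromene-2,10-dione F8. MeMgBr under the conditions of step 6 should give 7,2',4'-tris-O-(tert-butyldimethylsilyl) luteone hydride F9. Bu4NF buffered with AcOH in THF at 0 °C should then release 16.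

**Further compounds**

F1 | step 3 | 2-[2,4-bis(benzyloxy)phenyl]-1-(2,4,6-trihydroxyphenyl)ethanone | O=C(Cc1ccc(OCc2ccccc2)cc1OCc1ccccc1)c1c(O)cc(O)cc1O
F2 | step 3 | 3-[2,4-bis(benzyloxy)phenyl]-5,7-dihydroxy-4H-chromen-4-one | O=c1c(-c2ccc(OCc3ccccc3)cc2OCc2ccccc2)coc2cc(O)cc(O)c12
F3 | step 3 | 7-(benzyloxy)-3-[2,4-bis(benzyloxy)phenyl]-5-hydroxy-4H-chromen-4-one | O=c1c(-c2ccc(OCc3ccccc3)cc2OCc2ccccc2)coc2cc(OCc3ccccc3)cc(O)c12
F4 | step 3 | 7-(benzyloxy)-3-[2,4-bis(benzyloxy)phenyl]-5-hydroxy-6-iodo-4H-chromen-4-one | O=c1c(-c2ccc(OCc3ccccc3)cc2OCc2ccccc2)coc2cc(OCc3ccccc3)c(I)c(O)c12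
F5 | step 3 | ethyl 3-{7-(benzyloxy)-3-[2,4-bis(benzyloxy)phenyl]-5-hydroxy-4-oxo-4H-chromen-6-yl}propanoate | CCOC(=O)CCc1c(OCc2ccccc2)cc2occ(-c3ccc(OCc4ccccc4)cc3OCc3ccccc3)c(=O)c2c1O
F6 | step 6 | 3-[2,4-bis(benzyloxy)phenyl]-5,7-dihydroxy-6-(3-hydroxy-3-methylbutyl)-4H-chromen-4-one | CC(C)(O)CCc1c(O)cc2occ(-c3ccc(OCc4ccccc4)cc3OCc3ccccc3)c(=O)c2c1O
F7 | step 7 | 9-(2,4-dihydroxyphenyl)-5-hydroxy-3,4-dihydro-2H,10H-pyrano[2,3-f]chromene-2,10-dione | O=C1CCc2c(O)cc3occ(-c4ccc(O)cc4O)c(=O)c3c2O1
F8 | step 7 | 5-(tert-butyldimethylsilyloxy)-9-[2,4-bis(tert-butyldimethylsilyloxy)phenyl]-3,4-dihydro-2H,10H-pyrano[2,3-f]chromene-2,10-dione | O=C1CCc2c(O[Si](C)(C)C(C)(C)C)cc3occ(-c4ccc(O[Si](C)(C)C(C)(C)C)cc4O[Si](C)(C)C(C)(C)C)c(=O)c3c2O1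
F9 | step 7 | 7,2',4'-tris-O-(tert-butyldimethylsilyl) luteone hydride | CC(C)(O)CCc1c(O[Si](C)(C)C(C)(C)C)cc2occ(-c3ccc(O[Si](C)(C)C(C)(C)C)cc3O[Si](C)(C)C(C)(C)C)c(=O)c2c1O
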